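**Retrosynthetic overview**

- The pyridine ring is formed last. The target is opened across N1–C8a and C4–C4a to an achiral 4-aryl-4-(2-formamidoethyl)cyclohexanone plus 3-aminoacrolein (malondialdehyde + ammonia), the condensation by which the pyridine ring of the Sceletium bases is thought to arise from a seco-mesembrine ketone.
- The stereocentre is not made beforehand. A chiral amine catalyst selects one of the two enantiotopic α-CH2 groups of that ketone during the annulation, and this choice alone fixes C6 as (S).
- The ketone comes from a 4-aryl-cyclohex-2-enone by hydrogenation; its quaternary carbon is made by γ-arylation of a β,γ-unsaturated ketone with 4-bromoveratrole.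
- The carbocycle is not constructed: it is the Birch-reduced arene of 4-methoxy-N-methylphenethylamine, as the tyrosine-derived ring is in nature.
- Ring order: dimethoxyphenyl ring (bought), carbocycle (from an arene, steps 1–4), pyridine (step 5).

Assumption: the sense of induction in step 5 follows the working model stated there (L-configured catalyst, electrophile entering trans to the aryl group); if a pilot run gives the (R)-product, the D-configured catalyst is used with nothing else changed.

**Route**

Step 1
Reactants: 1 2-(4-methoxyphenyl)-N-methylethan-1-amine (4-methoxy-N-methylphenethylamine)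
Product: 2 2-(4-methoxycyclohexa-1,4-dien-1-yl)-N-methylethan-1-amine
Conditions: Li (2.5 equiv), t-BuOH (2.5 equiv), NH3(l)/THF, −78 to −33 °C; then H2O
Reagents that add atoms: none
Why: Birch reduction of a para-alkyl anisole gives the 2,5-dihydro product with the enol ether and the alkyl-bearing alkene unconjugated, the secondary amine and the non-benzylic C–N bond are inert to Li/NH3, and no stereocentre is formed.

Step 2
Reactants: 2 2-(4-methoxycyclohexa-1,4-dien-1-yl)-N-methylethan-1-amine
Product: 4 N-methyl-N-[2-(4-oxocyclohex-1-en-1-yl)ethyl]formamide, via formamide dienol ether 3 (not isolated)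
Conditions: HCO2Et (neat), 55 °C; evaporate; then (CO2H)2 (10 mol %), THF/H2O, 20 °C
Reagents that add atoms: ethyl formate (CCOC=O); water (O)
Why: Aminolysis of ethyl formate N-formylates the secondary amine under neutral conditions that spare the enol ether, and mild oxalic acid hydrolysis then unmasks the ketone kinetically as the β,γ-unsaturated isomer without moving the trisubstituted alkene into conjugation; no stereocentre is formed.

Step 3
Reactants: 4 N-methyl-N-[2-(4-oxocyclohex-1-en-1-yl)ethyl]formamide; 5 4-bromo-1,2-dimethoxybenzene
Product: 6 rac-N-{2-[1-(3,4-dimethoxyphenyl)-4-oxocyclohex-2-en-1-yl]ethyl}-N-methylformamide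
Conditions: Pd(OAc)2 (2 mol %), XPhos (4 mol %), Cs2CO3 (1.5 equiv), toluene, 80 °C
Reagents that add atoms: none
Why: Palladium-catalysed γ-arylation of a β,γ-unsaturated ketone: the extended dienolate formed with Cs2CO3 is arylated at its γ-terminus under a bulky biarylphosphine, which creates the quaternary carbon and leaves the conjugated enone; the product is racemic, which is harmless because step 4 removes the element of chirality.

Step 4
Reactants: 6 rac-N-{2-[1-(3,4-dimethoxyphenyl)-4-oxocyclohex-2-en-1-yl]ethyl}-N-methylformamide
Product: 7 N-{2-[1-(3,4-dimethoxyphenyl)-4-oxocyclohexyl]ethyl}-N-methylformamide (achiral)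
Conditions: H2 (1 atm), Pd/C (10 wt % Pd), EtOAc, 20 °C
Reagents that add atoms: none
Why: Heterogeneous hydrogenation of the disubstituted enone C=C is much faster than ketone, arene or formamide reduction, and saturating it makes the two ring arms identical, so 7 is achiral with a prochiral C4.

Step 5
Reactants: 7 N-{2-[1-(3,4-dimethoxyphenyl)-4-oxocyclohexyl]ethyl}-N-methylformamide; 8 (2E)-3-aminoprop-2-enal (3-aminoacrolein)
Product: 10 N-{2-[(6S)-6-(3,4-dimethoxyphenyl)-5,6,7,8-tetrahydroquinolin-6-yl]ethyl}-N-methylformamide, via aminodienone 9 (not isolated)
Conditions: 8 (2 equiv, in portions), (2S,4R)-4-(tert-butyldiphenylsilyloxy)pyrrolidine-2-carboxylic acid (20 mol %), CHCl3/DMSO 4:1, 20 °C, 72 h; then AcOH, 60 °C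
Reagents that add atoms: none
Why: Proposed new method: the proline-type catalyst forms an enamine toward one of the two enantiotopic α-CH2 groups of 7 and its carboxylic acid delivers the aldehyde carbon of 8 to one enamine face (the (2S)-sense of L-proline aldol reactions), the electrophile entering trans to the aryl group on C4 (working model, not secured by precedent); loss of water gives aminodienone 9 with the new ring already committed to that arm, and acid-promoted E/Z isomerisation and cyclodehydration (as in the Bohlmann–Rahtz and Breitmaier pyridine syntheses) aromatise it, so the choice of arm alone sets the remote quaternary C6 as (S); the closest known reaction type is the amine-catalysed enantioselective Friedländer condensation of 4-substituted cyclohexanones with 2-aminobenzaldehydes (desymmetrising aldol condensation, then cyclodehydration), extended here to the non-benzo aminoaldehyde and to a 4,4-disubstituted ketone.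

**Compound list**

1 | 2-(4-methoxyphenyl)-N-methylethan-1-amine | CNCCc1ccc(OC)cc1 | starting material
2 | 2-(4-methoxycyclohexa-1,4-dien-1-yl)-N-methylethan-1-amine | CNCCC1=CCC(OC)=CC1 | intermediate
3 | N-[2-(4-methoxycyclohexa-1,4-dien-1-yl)ethyl]-N-methylformamide | O=CN(C)CCC1=CCC(OC)=CC1 | intermediate
4 | N-methyl-N-[2-(4-oxocyclohex-1-en-1-yl)ethyl]formamide | O=CN(C)CCC1=CCC(=O)CC1 | intermediate
5 | 4-bromo-1,2-dimethoxybenzene | COc1ccc(Br)cc1OC | starting material
6 | rac-N-{2-[1-(3,4-dimethoxyphenyl)-4-oxocyclohex-2-en-1-yl]ethyl}-N-methylformamide (racemate) | COc1ccc(C2(CCN(C)C=O)C=CC(=O)CC2)cc1OC | intermediate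
7 | N-{2-[1-(3,4-dimethoxyphenyl)-4-oxocyclohexyl]ethyl}-N-methylformamide (achiral) | COc1ccc(C2(CCN(C)C=O)CCC(=O)CC2)cc1OC | intermediate
8 | (2E)-3-aminoprop-2-enal | N/C=C/C=O | starting material
9 | N-{2-[(1S,3E)-3-[(2E)-3-aminoprop-2-en-1-ylidene]-1-(3,4-dimethoxyphenyl)-4-oxocyclohexyl]ethyl}-N-methylformamide | COc1ccc([C@@]2(CCN(C)C=O)CCC(=O)/C(=C/C=C/N)C2)cc1OC | intermediate
10 | N-{2-[(6S)-6-(3,4-dimethoxyphenyl)-5,6,7,8-tetrahydroquinolin-6-yl]ethyl}-N-methylformamide (N-formyltortuosamine) | COc1ccc([C@@]2(CCN(C)C=O)CCc3ncccc3C2)cc1OC | target

**Step count and risks**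

Total step count: 5. Longest linear sequence: 5 steps (1 → 2 → 4 → 6 → 7 → 10); 5 and 8 are bought.

Most likely to fail, first: step 5. The catalyst must tell an aryl group from an alkyl chain three bonds away, so the enantiomeric excess and even its sense are uncertain. The vinylogous amide 8 is a weak electrophile and can self-condense, and an uncatalysed imine pathway would give racemate. The enantiomeric excess of 10 is measured by chiral HPLC.

The fallback sets out from 6 and returns at 10, and moves the stereo-determining event to a known desymmetrisation. Enone 6 is dehydrogenated with IBX in DMSO at 80 °C to the achiral N-{2-[1-(3,4-dimethoxyphenyl)-4-oxocyclohexa-2,5-dien-1-yl]ethyl}-N-methylformamide F1. A copper hydride catalyst with a chiral bisphosphine (Cu(OAc)2, Ph-BPE, (EtO)2MeSiH, t-BuOH, toluene; ligand enantiomer chosen in a pilot run) reduces one of the two enantiotopic enone C=C bonds to give the (S)-enone F2, the single-enantiomer form of 6. F2 has only one enolisable α-CH2, because the other α-carbon is vinylic. Plain condensation with 8 (NH4OAc cat., AcOH, 80 °C) can therefore only fuse the pyridine onto the saturated arm, giving the (S)-5,6-dihydroquinoline F3. Hydrogenation of its 7,8-alkene (H2, Pd/C, EtOAc) gives 10.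

Second: step 3. Arylation may go to the α-carbon instead of the γ-carbon, or reductive elimination at a fully substituted carbon may be slow.

The fallback sets out from 4 and returns at 7, so that step 4 is skipped. The aryl group is delivered to a tertiary radical instead of a dienolate. Hydrogen-atom transfer from an iron hydride (Fe(acac)3, PhSiH3) to the trisubstituted alkene of 4 gives the tertiary radical. A nickel catalyst (NiBr2·diglyme, 4,4′-di-tert-butyl-2,2′-bipyridine) couples it with 4-iodo-1,2-dimethoxybenzene. This is a Markovnikov hydroarylation with aqueous NaHCO3 work-up, and the product is 7 itself; no compound outside the list is made (F0).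

Third: step 2. The β,γ-unsaturated ketone 4 may slip into conjugation or self-condense on isolation.

The fallback sets out from 2 and returns at 6. After the same formylation to 3, the enol ether is hydrolysed with aqueous HCl in THF all the way to the stable conjugated isomer rac-N-methyl-N-[2-(4-oxocyclohex-2-en-1-yl)ethyl]formamide F4. F4 is deprotonated at its γ-carbon with NaOt-Bu to the same extended dienolate and arylated with 5 under the palladium catalyst of step 3 to give 6.

**Further compounds**

F1 | step 5 | N-{2-[1-(3,4-dimethoxyphenyl)-4-oxocyclohexa-2,5-dien-1-yl]ethyl}-N-methylformamide | COc1ccc(C2(CCN(C)C=O)C=CC(=O)C=C2)cc1OC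
F2 | step 5 | N-{2-[(1S)-1-(3,4-dimethoxyphenyl)-4-oxocyclohex-2-en-1-yl]ethyl}-N-methylformamide | COc1ccc([C@@]2(CCN(C)C=O)C=CC(=O)CC2)cc1OC
F3 | step 5 | N-{2-[(6S)-6-(3,4-dimethoxyphenyl)-5,6-dihydroquinolin-6-yl]ethyl}-N-methylformamide | COc1ccc([C@@]2(CCN(C)C=O)C=Cc3ncccc3C2)cc1OC
F0 | step 3 | none | none
F4 | step 2 | rac-N-methyl-N-[2-(4-oxocyclohex-2-en-1-yl)ethyl]formamide | O=CN(C)CCC1C=CC(=O)CC1
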